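**Remark:** the target has no stereocentre and no stereogenic double bond (each prenyl C=C carries two methyl groups). It is achiral, so the route needs no stereocontrol. Prenyl = 3-methylbut-2-en-1-yl throughout.

## Retrosynthetic overview

1. Target 21 ← benzylic TBS ether 20 (desilylation).
2. Key cut in ring A (the methyl benzoate ring): both bonds at the adjacent carbons C6 and C1 are broken, i.e. the diaryl ether bond C6–O(ring B) and the C1–CO2Me bond. Forward, this is a three-component union of the ring-B phenoxide (from 10), 3-(prenyloxy)benzyne (from 15) and CO2, then MeI. The O-prenyl group at C2 of ring A steers the phenoxide to C6 and places the carbanion at C1.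
3. Ring-B unit 10 ← 5-bromo-2-hydroxy-4-methoxybenzaldehyde 1: O-prenylation, CHO→OH, C-prenylation at the bromide, ortho-hydroxymethylation, bis-silylation.
4. Aryne precursor 15 ← 2-bromoresorcinol 11: mono-prenylation, then silylation / retro-Brook / triflation.
5. No ring is formed; both benzene rings are bought.

Key step: step 8

## Route

Step 1
Reactants: 1 5-bromo-2-hydroxy-4-methoxybenzaldehyde; 2 prenyl bromide (1-bromo-3-methylbut-2-ene)
Product: 3 5-bromo-4-methoxy-2-(prenyloxy)benzaldehyde
Conditions: K2CO3, DMF, rt
Reagents that add atoms: none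
Why: Williamson O-alkylation of the phenoxide with a reactive allylic bromide should be clean because the aldehyde and the aryl bromide are inert to carbonate base.

Step 2
Reactants: 3 5-bromo-4-methoxy-2-(prenyloxy)benzaldehyde
Product: 5 5-bromo-4-methoxy-2-(prenyloxy)phenol, via aryl formate 4 (not isolated)
Conditions: 30% aq H2O2, H2SO4 (cat.), MeOH, 0 °C → rt
Reagents that add atoms: hydrogen peroxide OO
Why: In this acid-catalysed Dakin-type Baeyer–Villiger oxidation the electron-rich 2,4-dialkoxyaryl group migrates to oxygen and the formate is methanolysed in the flask, while the prenyl C=C should survive because no peracid is present.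

Step 3
Reactants: 5 5-bromo-4-methoxy-2-(prenyloxy)phenol; 6 prenylboronic acid pinacol ester
Product: 7 4-methoxy-5-prenyl-2-(prenyloxy)phenol
Conditions: Pd-PEPPSI-IPent (2 mol%), 5 M aq KOH, THF, 70 °C, degassed
Reagents that add atoms: none
Why: Suzuki–Miyaura allyl–aryl coupling with a bulky NHC–Pd catalyst is known to transfer 3,3-disubstituted allylboronates through the unsubstituted α-carbon, so the linear prenyl arene should form and the phenol is tolerated as its phenoxide.

Step 4
Reactants: 7 4-methoxy-5-prenyl-2-(prenyloxy)phenol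
Product: 9 2-(hydroxymethyl)-4-methoxy-3-prenyl-6-(prenyloxy)phenol, via benzodioxaborin 8 (not isolated)
Conditions: PhB(OH)2, (CH2O)n, EtCO2H (cat.), PhH, reflux (Dean–Stark); then propane-1,3-diol, THF, rt
Reagents that add atoms: paraformaldehyde (as formaldehyde) C=O; phenylboronic acid OB(O)c1ccccc1 (boron and phenyl in 8 only)
Why: In the Nagata ortho-hydroxymethylation the aryloxy(phenyl)borane delivers formaldehyde to the only free ortho position, and the cyclic boronate is then released by transesterification with a 1,3-diol.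

Step 5
Reactants: 9 2-(hydroxymethyl)-4-methoxy-3-prenyl-6-(prenyloxy)phenol
Product: 10 bis-TBS ether of 9 (aryl O–TBS and benzylic O–TBS)
Conditions: TBSCl, imidazole, DMAP (cat.), DMF, rt → 40 °C
Reagents that add atoms: tert-butyldimethylsilyl chloride CC(C)(C)[Si](C)(C)Cl
Why: Imidazole-promoted silylation of both hydroxyl groups removes every O–H and gives an aryl silyl ether that fluoride cleaves much faster than the benzylic one.

Step 6
Reactants: 11 2-bromobenzene-1,3-diol; 2 prenyl bromide
Product: 12 2-bromo-3-(prenyloxy)phenol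
Conditions: K2CO3, acetone, reflux; 11 in threefold excess (recovered)
Reagents that add atoms: none
Why: Williamson alkylation of a symmetrical diol used in excess should give mainly the mono-ether, which is separable from recovered diol and a little bis-ether.

Step 7
Reactants: 12 2-bromo-3-(prenyloxy)phenol
Product: 15 3-(prenyloxy)-2-(trimethylsilyl)phenyl trifluoromethanesulfonate, via trimethylsilyl ether 13 (not isolated), via lithium phenoxide 14 (not isolated)
Conditions: HMDS, THF, 70 °C, evaporate; n-BuLi, THF, −78 °C; Tf2O, −78 °C → rt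
Reagents that add atoms: hexamethyldisilazane C[Si](C)(C)N[Si](C)(C)C; trifluoromethanesulfonic anhydride O=S(=O)(OS(=O)(=O)C(F)(F)F)C(F)(F)F; n-butyllithium [Li]CCCC (lithium in 14 only)
Why: O-silylation, bromine–lithium exchange with anionic 1,3-O→C silyl shift (retro-Brook) and O-triflation of the resulting phenoxide is the standard one-pot route from 2-bromophenols to 2-silylaryl triflates, and at −78 °C the exchange should outrun any attack on the prenyl ether.

Step 8
Reactants: 10 bis-TBS ether of 9; 15 3-(prenyloxy)-2-(trimethylsilyl)phenyl trifluoromethanesulfonate; 16 carbon dioxide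
Product: 20 methyl 2-{2-[(tert-butyldimethylsilyloxy)methyl]-4-methoxy-3-prenyl-6-(prenyloxy)phenoxy}-6-(prenyloxy)benzoate, via potassium phenoxide 17 (not isolated), via aryne 18 (not isolated), via potassium carboxylate 19 (not isolated)
Conditions: KF (2.5 equiv), 18-crown-6, CO2 (1 atm), THF, 0 °C, slow addition of 15; then MeI, DMF, rt
Reagents that add atoms: iodomethane CI; potassium fluoride [K+].[F-] (potassium in 17 and 19 only)
Why: Proposed new method: fluoride cleaves the aryl O–Si bond of 10 to give the aprotic phenoxide 17 and, by 1,2-elimination from 15, the aryne 18; 17 adds to the aryne carbon meta to the O-prenyl group, the resulting aryl anion (flanked by the new aryloxy group and the prenyloxy group) is carboxylated by CO2 to 19, and iodomethane esterifies 19 in the same flask. The closest known reaction types are the three-component coupling of arynes, amines and CO2 to anthranilic acids under KF/18-crown-6 in THF, and the addition of phenoxides to silylaryl-triflate-derived arynes with capture of the aryl anion by an internal ester (xanthone synthesis); what is new is intermolecular CO2 capture of a phenoxide–aryne adduct. No ring is closed and no stereocentre is formed. The step needs regioselective C–O bond formation at the distal aryne carbon, which the inductive effect and aryne distortion of the 3-alkoxy group secure, as in known additions to 3-alkoxybenzynes. It also needs carboxylation to outrun protonation, which is secured by the absence of any O–H (phenoxide unmasked from its silyl ether, benzylic alcohol kept as TBS ether), by THF in place of acetonitrile and by the CO2 atmosphere. The benzylic TBS ether should survive because KF/18-crown-6 cleaves alkyl silyl ethers much more slowly than aryl silyl ethers at 0 °C.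

Step 9
Reactants: 20 methyl 2-{2-[(tert-butyldimethylsilyloxy)methyl]-4-methoxy-3-prenyl-6-(prenyloxy)phenoxy}-6-(prenyloxy)benzoate
Product: 21 methyl 2-[2-(hydroxymethyl)-4-methoxy-3-prenyl-6-(prenyloxy)phenoxy]-6-(prenyloxy)benzoate (target)
Conditions: TBAF, AcOH, THF, 0 °C → rt
Reagents that add atoms: none
Why: Fluoride desilylation buffered with acetic acid should free the benzylic alcohol while protonating the alkoxide before it can attack the nearby methyl ester, and it avoids acid that could cyclise the alcohol onto the adjacent prenyl group.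

## Compound list

1 | 5-bromo-2-hydroxy-4-methoxybenzaldehyde | O=Cc1cc(Br)c(OC)cc1O | starting material
2 | prenyl bromide (1-bromo-3-methylbut-2-ene) | CC(C)=CCBr | starting material
3 | 5-bromo-4-methoxy-2-(prenyloxy)benzaldehyde | O=Cc1cc(Br)c(OC)cc1OCC=C(C)C | intermediate
4 | 5-bromo-4-methoxy-2-(prenyloxy)phenyl formate | O=COc1cc(Br)c(OC)cc1OCC=C(C)C | intermediate
5 | 5-bromo-4-methoxy-2-(prenyloxy)phenol | Oc1cc(Br)c(OC)cc1OCC=C(C)C | intermediate
6 | prenylboronic acid pinacol ester (4,4,5,5-tetramethyl-2-prenyl-1,3,2-dioxaborolane) | CC(C)=CCB1OC(C)(C)C(C)(C)O1 | starting material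
7 | 4-methoxy-5-prenyl-2-(prenyloxy)phenol | Oc1cc(CC=C(C)C)c(OC)cc1OCC=C(C)C | intermediate
8 | 6-methoxy-2-phenyl-5-prenyl-8-(prenyloxy)-4H-1,3,2-benzodioxaborinine | COc1cc(OCC=C(C)C)c2OB(c3ccccc3)OCc2c1CC=C(C)C | intermediate
9 | 2-(hydroxymethyl)-4-methoxy-3-prenyl-6-(prenyloxy)phenol | OCc1c(O)c(OCC=C(C)C)cc(OC)c1CC=C(C)C | intermediate
10 | tert-butyl{[2-(tert-butyldimethylsilyloxy)-5-methoxy-6-prenyl-3-(prenyloxy)phenyl]methoxy}dimethylsilane | CC(C)(C)[Si](C)(C)OCc1c(O[Si](C)(C)C(C)(C)C)c(OCC=C(C)C)cc(OC)c1CC=C(C)C | intermediate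
11 | 2-bromobenzene-1,3-diol | Oc1cccc(O)c1Br | starting material
12 | 2-bromo-3-(prenyloxy)phenol | Oc1cccc(OCC=C(C)C)c1Br | intermediate
13 | [2-bromo-3-(prenyloxy)phenoxy]trimethylsilane | C[Si](C)(C)Oc1cccc(OCC=C(C)C)c1Br | intermediate
14 | lithium 3-(prenyloxy)-2-(trimethylsilyl)phenolate | [Li+].[O-]c1cccc(OCC=C(C)C)c1[Si](C)(C)C | intermediate
15 | 3-(prenyloxy)-2-(trimethylsilyl)phenyl trifluoromethanesulfonate | CC(C)=CCOc1cccc(OS(=O)(=O)C(F)(F)F)c1[Si](C)(C)C | intermediate
16 | carbon dioxide | O=C=O | starting material
17 | potassium 2-[(tert-butyldimethylsilyloxy)methyl]-4-methoxy-3-prenyl-6-(prenyloxy)phenolate | [K+].[O-]c1c(CO[Si](C)(C)C(C)(C)C)c(CC=C(C)C)c(OC)cc1OCC=C(C)C | intermediate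
18 | 3-(prenyloxy)benzyne (1,2-didehydro-3-(prenyloxy)benzene) | CC(C)=CCOC1=CC=CC#C1 | intermediate
19 | potassium 2-{2-[(tert-butyldimethylsilyloxy)methyl]-4-methoxy-3-prenyl-6-(prenyloxy)phenoxy}-6-(prenyloxy)benzoate | [K+].[O-]C(=O)c1c(OCC=C(C)C)cccc1Oc1c(OCC=C(C)C)cc(OC)c(CC=C(C)C)c1CO[Si](C)(C)C(C)(C)C | intermediate
20 | methyl 2-{2-[(tert-butyldimethylsilyloxy)methyl]-4-methoxy-3-prenyl-6-(prenyloxy)phenoxy}-6-(prenyloxy)benzoate | COC(=O)c1c(OCC=C(C)C)cccc1Oc1c(OCC=C(C)C)cc(OC)c(CC=C(C)C)c1CO[Si](C)(C)C(C)(C)C | intermediate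
21 | methyl 2-[2-(hydroxymethyl)-4-methoxy-3-prenyl-6-(prenyloxy)phenoxy]-6-(prenyloxy)benzoate | COC(=O)c1c(OCC=C(C)C)cccc1Oc1c(OCC=C(C)C)cc(OC)c(CC=C(C)C)c1CO | target

## Step count and risks

Total steps: 9. Longest linear sequence: 7 (steps 1, 2, 3, 4, 5, 8, 9); steps 6 and 7 make the aryne precursor in a side branch.

**Step 8 (Proposed new method).** The aryl anion may be protonated before it meets CO2, which would give the plain diaryl ether. The benzylic silyl ether may be lost to fluoride, or the carboxylate may be O-arylated by a second aryne. The fallback uses known chemistry, sets out from 10 and returns at 20. The aryl silyl ether of 10 is cleaved selectively with K2CO3 in MeOH to 2-[(tert-butyldimethylsilyloxy)methyl]-4-methoxy-3-prenyl-6-(prenyloxy)phenol F1. Commercial methyl 2-bromo-6-hydroxybenzoate is O-alkylated with 2 (K2CO3, DMF) to methyl 2-bromo-6-(prenyloxy)benzoate F2. F1 and F2 are then joined by a copper-catalysed Ullmann diaryl ether coupling (CuI, picolinic acid, K3PO4, DMSO, 90 °C), where the ortho ester assists the aryl bromide, to give 20.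

**Step 2.** The acid may solvolyse or cleave the prenyl ether, and the electron-rich phenol may be oxidised further. The fallback sets out from 1 and returns at 5; it carries a less oxidisable allyl group through the oxidation and converts it to prenyl afterwards. Compound 1 is O-allylated (allyl bromide, K2CO3, DMF) to 2-(allyloxy)-5-bromo-4-methoxybenzaldehyde F3. Baeyer–Villiger oxidation with mCPBA in CH2Cl2, which epoxidises a monosubstituted allyl ether far more slowly than a prenyl group, gives 2-(allyloxy)-5-bromo-4-methoxyphenyl formate F4. K2CO3 in MeOH cleaves this to 2-(allyloxy)-5-bromo-4-methoxyphenol F5. Olefin cross-metathesis of F5 with 2-methylbut-2-ene (Grubbs second-generation catalyst, 40 °C) turns the allyl ether into the prenyl ether 5.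

**Step 3.** The allyl group may transfer through its γ-carbon to give the 1,1-dimethylallyl isomer, the boronate may protodeboronate, or palladium may ionise the O-prenyl ether. The fallback sets out from 5 and returns at 7; it reverses the polarity of the coupling. Compound 5 is silylated (TBSCl, imidazole, DMF) to tert-butyl[5-bromo-4-methoxy-2-(prenyloxy)phenoxy]dimethylsilane F6. Bromine–lithium exchange (n-BuLi, THF, −78 °C) gives [5-(tert-butyldimethylsilyloxy)-2-methoxy-4-(prenyloxy)phenyl]lithium F7. This is transmetallated with CuBr·SMe2 and alkylated with 2 at its unsubstituted carbon to give tert-butyl[4-methoxy-5-prenyl-2-(prenyloxy)phenoxy]dimethylsilane F8. TBAF in THF then releases 7.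

## Further compounds

F1 | step 8 | 2-[(tert-butyldimethylsilyloxy)methyl]-4-methoxy-3-prenyl-6-(prenyloxy)phenol | CC(C)(C)[Si](C)(C)OCc1c(O)c(OCC=C(C)C)cc(OC)c1CC=C(C)C
F2 | step 8 | methyl 2-bromo-6-(prenyloxy)benzoate | COC(=O)c1c(Br)cccc1OCC=C(C)C
F3 | step 2 | 2-(allyloxy)-5-bromo-4-methoxybenzaldehyde | O=Cc1cc(Br)c(OC)cc1OCC=C
F4 | step 2 | 2-(allyloxy)-5-bromo-4-methoxyphenyl formate | O=COc1cc(Br)c(OC)cc1OCC=C
F5 | step 2 | 2-(allyloxy)-5-bromo-4-methoxyphenol | Oc1cc(Br)c(OC)cc1OCC=C
F6 | step 3 | tert-butyl[5-bromo-4-methoxy-2-(prenyloxy)phenoxy]dimethylsilane | CC(C)(C)[Si](C)(C)Oc1cc(Br)c(OC)cc1OCC=C(C)C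
F7 | step 3 | [5-(tert-butyldimethylsilyloxy)-2-methoxy-4-(prenyloxy)phenyl]lithium | [Li]c1cc(O[Si](C)(C)C(C)(C)C)c(OCC=C(C)C)cc1OC
F8 | step 3 | tert-butyl[4-methoxy-5-prenyl-2-(prenyloxy)phenoxy]dimethylsilane | CC(C)(C)[Si](C)(C)Oc1cc(CC=C(C)C)c(OC)cc1OCC=C(C)C
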